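The numbers in the tables were generated by integration from invented constants; scatter was added.

We start from an easy step: the dawn run and the noon run have the same charge of starting material and differ in enzyme loading by a factor of 1.50, and dawn's 20.6% of target at 10.0 min matches noon's 20.9% at 15.0 min. So we read noon as dawn in slow motion, its minutes divided by that factor, and the flask asked about is the dawn run followed further.

| setting | dawn | noon | flask |
|---|---|---|---|
| starting material | 20 mM | 20 mM | 20 mM |
| enzyme | 9.3 × 10⁻⁴ mol% | 6.2 × 10⁻⁴ mol% | 9.3 × 10⁻⁴ mol% |
| remark | the very flask that is asked about, followed so far | run made earlier |  |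
| time |  |  | 30 min |

| run | time / min | target / % | starting material / % |
|---|---|---|---|
| dawn | 0.667 | 28.3 | 70.4 |
| dawn | 1.00 | 40.4 | 58.0 |
| dawn | 1.50 | 53.4 | 39.2 |
| dawn | 2.50 | 65.3 | 13.7 |
| dawn | 4.00 | 52.0 | 1.0 |
| dawn | 6.00 | 35.2 | 0 |
| dawn | 10.0 | 20.6 | 0.4 |
| noon | 0.667 | 19.5 | 80.3 |
| noon | 1.33 | 36.6 | 61.0 |
| noon | 2.50 | 57.8 | 32.8 |
| noon | 4.00 | 65.7 | 10.7 |
| noon | 8.00 | 41.2 | 0.7 |
| noon | 15.0 | 20.9 | 0.2 |
| noon | 30.0 | 6.9 | 0.5 |

(readings scatter by 0.5 percentage points)



- the best time, 30 min at the latest, for target
- the amount of target, in percent of the starting material charged, at that time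
- the first time at which target reaches 33%, in the same percent, in min

In the first instants of the dawn run, c(starting material) falls and target takes up what goes, since the two readings add to 98.7% at 0.667 min. They add to 79.0% at 2.50 min, so in the middle target is being lost while it is still being made. By a straight line between the dawn readings, c(target) passes 33% at 0.796 min. The two highest readings are dawn's 65.3% at 2.50 min and noon's 65.7% at 4.00 min, which is 2.67 min on the clock of this flask. Their gap of 0.4 percentage points stands against a scatter of 0.5 points, so we commit to a top near 2.58 min at about 65.5%.

For the end we freeze the enzyme's work on target: with c(starting material) read at 0.2% by noon's 15.0 min, we take the fall of target as pseudo-first-order. The tail constant, the fraction of target lost per minute late in this flask, taken from noon's last two readings and multiplied by the factor, is 0.111 min⁻¹. Noon's earlier pair gives 0.145 min⁻¹, so the fall slows with time, and we use the later value. From dawn's last reading the constant puts target at 2.24% at 30 min.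

The forecast put the top a little later and higher than we do, giving 66% (from 65% to 67.2%) at 2.7 min (from 2.4 min to 3 min) and 33% at 0.79 min (from 0.76 min to 0.83 min), saying “The peak comes where formation falls to equal loss”. The flask gives 65.4% at 2.52 min and reaches 33% at 0.793 min.

    starting material + enzyme ⇌ complex (K = 146 L mol⁻¹, k = 3.78 × 10⁶ L mol⁻¹ s⁻¹)
    complex → enzyme + target (k = 68000 min⁻¹)
    enzyme + target → enzyme + over-reaction product (k = 17800 L mol⁻¹ s⁻¹)
    target + enzyme ⇌ isomer of the product + enzyme, rate k4*[enzyme]*[target] forward; the back reaction follows from the equilibrium constant (K = 0.510, k = 20600 L mol⁻¹ s⁻¹)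

In the flask, target falls from 11.4% at 15.0 min to 1.96% at 30 min, where the tail constant gives 2.16%, and isomer of the product goes alongside from 7.89% to 1.35%, while the relaxation half-life of that pair by their own step at 30 min, 1.02 min, is shorter than the tail's half-life of 6.24 min. Run backwards from dawn's reading at 10.0 min, the constant gives 25.7% of target for the neighbour flask, the same charge read at 8.0 min, which holds 26.7%.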